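**Retrosynthetic overview**

- The target is the free acid of a depside; the last disconnection is acidolysis of a tert-butyl ester on ring B C1.
- The strategy rests on ring B, the 2,4-dihydroxy-6-propylbenzoic acid ring with the depside oxygen on C3 between the two phenols. Its six carbons plus the propyl chain are C2–C10 of a 3,5,7-trioxodecanoate, with the ring A aroyloxy group on chain C4. The ring B C1–C6 bond is made by aldol attack of chain C2 on the C7 ketone.
- The open chain is cut at C4–C5: dianion of tert-butyl 4-(aroyloxy)acetoacetate plus a ketal-masked 3-oxohexanoyl Weinreb amide (from ethyl 3-oxohexanoate), then unmasking of C7.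
- The acyloxy keto ester comes from O-alkylation of 2,4-dimethoxy-6-propylbenzoic acid with tert-butyl 4-chloroacetoacetate. The acid comes from 3,5-dimethoxybenzaldehyde by Wittig reaction, hydrogenation, bromination and carboxylation.
- Ring order: ring A is carried from a bought arene; ring B is the only ring formed, in the penultimate step.

Key step: step 11

Assumption: compound 20 is drawn as the triketo tautomer although it will exist largely as enols; its C4 centre is racemic and is erased on aromatization, and the target has no stereocentre.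

**Route**

Step 1
Reactants: 1 3,5-dimethoxybenzaldehyde
Product: 2 1,3-dimethoxy-5-(prop-1-en-1-yl)benzene (E/Z mixture)
Conditions: EtPPh3Br (1.2 equiv), KOtBu (1.2 equiv), THF, 0 °C → rt
Reagents that add atoms: ethyltriphenylphosphonium bromide, CC[P+](c1ccccc1)(c1ccccc1)c1ccccc1.[Br-]
Why: Wittig olefination of an aromatic aldehyde with a non-stabilized ylide is reliable, and the alkene geometry is irrelevant because the double bond is hydrogenated next.

Step 2
Reactants: 2 1,3-dimethoxy-5-(prop-1-en-1-yl)benzene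
Product: 3 1,3-dimethoxy-5-propylbenzene
Conditions: H2 (1 atm), 10% Pd/C, EtOAc, rt
Reagents that add atoms: none
Why: Catalytic hydrogenation saturates the styrene-type alkene and leaves the arene and the aryl methyl ethers untouched.

Step 3
Reactants: 3 1,3-dimethoxy-5-propylbenzene
Product: 4 2-bromo-1,5-dimethoxy-3-propylbenzene
Conditions: NBS (1.0 equiv), MeCN, 0 °C → rt
Reagents that add atoms: N-bromosuccinimide, O=C1CCC(=O)N1Br
Why: Electrophilic aromatic bromination goes to the position para to one methoxy group and ortho to the other (next to propyl), as with 3,5-dimethoxytoluene, rather than to the more crowded position between the two methoxy groups, and one equivalent at low temperature limits dibromination.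

Step 4
Reactants: 4 2-bromo-1,5-dimethoxy-3-propylbenzene
Product: 7 2,4-dimethoxy-6-propylbenzoic acid, via aryllithium 5 (not isolated), via lithium carboxylate 6 (not isolated)
Conditions: n-BuLi (1.05 equiv), THF, −78 °C; CO2; then aq. HCl
Reagents that add atoms: carbon dioxide, O=C=O
Why: Bromine–lithium exchange at −78 °C is faster than ring or benzylic deprotonation, and carboxylation of the aryllithium places the carboxyl group exactly at the brominated carbon.

Step 5
Reactants: 7 2,4-dimethoxy-6-propylbenzoic acid; 8 tert-butyl 4-chloro-3-oxobutanoate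
Product: 10 tert-butyl 4-[(2,4-dimethoxy-6-propylbenzoyl)oxy]-3-oxobutanoate, via caesium carboxylate 9 (not isolated)
Conditions: Cs2CO3 (0.5 equiv), DMF, rt; then 8 (1.1 equiv), NaI (0.1 equiv), 0 °C → rt
Reagents that add atoms: none
Why: SN2 O-alkylation of a caesium carboxylate by an α-chloro ketone (Finkelstein-assisted) esterifies the di-ortho-substituted acid without attack at its hindered acyl carbon, and exactly half an equivalent of carbonate leaves no free base to enolize the keto ester.

Step 6
Reactants: 11 ethyl 3-oxohexanoate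
Product: 12 ethyl 2-(2-propyl-1,3-dioxolan-2-yl)acetate
Conditions: ethylene glycol (3 equiv), pTsOH·H2O (cat.), toluene, reflux, Dean–Stark
Reagents that add atoms: ethylene glycol, OCCO
Why: Acid-catalysed ketalization with azeotropic water removal masks the ketone of the β-keto ester as a dioxolane and so removes the acidic methylene that would quench the dianion in step 9.

Step 7
Reactants: 12 ethyl 2-(2-propyl-1,3-dioxolan-2-yl)acetate
Product: 14 2-(2-propyl-1,3-dioxolan-2-yl)acetic acid, via lithium carboxylate 13 (not isolated)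
Conditions: LiOH (1.5 equiv), THF/H2O, rt; then cold 1 M HCl to pH 3–4, immediate extraction
Reagents that add atoms: lithium hydroxide, [Li+].[OH-]
Why: Saponification of the ethyl ester runs under basic conditions to which the dioxolane is inert, and brief cold acidification frees the acid without hydrolysing the ketal.

Step 8
Reactants: 14 2-(2-propyl-1,3-dioxolan-2-yl)acetic acid
Product: 16 N-methoxy-N-methyl-2-(2-propyl-1,3-dioxolan-2-yl)acetamide, via acyl imidazole 15 (not isolated)
Conditions: carbonyldiimidazole (1.1 equiv), CH2Cl2, rt; then MeNHOMe·HCl (1.2 equiv), rt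
Reagents that add atoms: N,O-dimethylhydroxylamine hydrochloride, CNOC.Cl
Why: Carbonyldiimidazole activation followed by aminolysis of the acyl imidazole gives the Weinreb amide under near-neutral conditions that spare the ketal.

Step 9
Reactants: 10 tert-butyl 4-[(2,4-dimethoxy-6-propylbenzoyl)oxy]-3-oxobutanoate; 16 N-methoxy-N-methyl-2-(2-propyl-1,3-dioxolan-2-yl)acetamide
Product: 19 tert-butyl 4-[(2,4-dimethoxy-6-propylbenzoyl)oxy]-3,5-dioxo-6-(2-propyl-1,3-dioxolan-2-yl)hexanoate (racemic at C4), via dilithium dianion 17 (not isolated), via tetrahedral adduct 18 (not isolated)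
Conditions: LiN(iPr)2 (2.05 equiv), THF, −78 °C; then 16 (1.1 equiv), −78 → −20 °C; AcOH quench at −40 °C
Reagents that add atoms: none
Why: This is the γ-acylation of a β-keto ester dianion by a Weinreb amide (Claisen-type condensation), in which the C4 terminus of the dienediolate is the most nucleophilic site, the chelated adduct 18 keeps the new ketone masked until the quench so that no acidic product consumes dianion, and the hindered aroyl carbonyl resists intramolecular acyl transfer at low temperature; the C4 centre forms racemic and is lost in step 11.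

Step 10
Reactants: 19 tert-butyl 4-[(2,4-dimethoxy-6-propylbenzoyl)oxy]-3,5-dioxo-6-(2-propyl-1,3-dioxolan-2-yl)hexanoate
Product: 20 tert-butyl 4-[(2,4-dimethoxy-6-propylbenzoyl)oxy]-3,5,7-trioxodecanoate (racemic at C4, enolizable)
Conditions: pTsOH·H2O (0.2 equiv), acetone/H2O (9:1), rt
Reagents that add atoms: water, O
Why: Acid-catalysed ketal hydrolysis with catalytic sulfonic acid in wet acetone at room temperature is too mild to ionize the tert-butyl ester or to cyclodehydrate the trione to a pyranone.

Step 11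
Reactants: 20 tert-butyl 4-[(2,4-dimethoxy-6-propylbenzoyl)oxy]-3,5,7-trioxodecanoate
Product: 22 tert-butyl 3-[(2,4-dimethoxy-6-propylbenzoyl)oxy]-2,4-dihydroxy-6-propylbenzoate, via cyclic aldol 21 (not isolated)
Conditions: Cs2CO3 (2.5 equiv), THF/t-BuOH (10:1), 0 °C → rt; then AcOH
Reagents that add atoms: none
Why: Carbonate converts 20 into its polyenolate, whose C2 carbon (the α-carbon of the β-keto ester) adds to the C7 ketone to form the C2–C7 bond, which is the C1–C6 bond of ring B, and aldol 21 then loses water by E1cB and tautomerizes at C3 and C5 to the arene, so that chain C4 with its aroyloxy group becomes ring B C3 between the two phenols. The closest known reaction is the biomimetic, base-mediated aldol aromatization of 3,5,7-triketo esters to β-resorcylates, applied here to a chain that carries an acyloxy group on C4. Ring B closes in a six-membered (enolendo)-exo-trig aldol mode. No stereocentre has to be controlled, because C4 of 20 and the three sp3 ring centres of 21 all become sp2 on aromatization. The step needs chemoselectivity for the C2-to-C7 aldol over the C8-to-C3 aldol, over Claisen closure of C6 onto C1, and over attack of the C2 or C6 enolate on the aroyl carbonyl. The much higher acidity of C2 than of C8, the poorly electrophilic tert-butyl ester, the shielding of the aroyl carbonyl by its ortho methoxy and ortho propyl groups, and a medium free of nucleophilic alcohols should secure it.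

Step 12
Reactants: 22 tert-butyl 3-[(2,4-dimethoxy-6-propylbenzoyl)oxy]-2,4-dihydroxy-6-propylbenzoate
Product: 23 3-[(2,4-dimethoxy-6-propylbenzoyl)oxy]-2,4-dihydroxy-6-propylbenzoic acid (target)
Conditions: CF3CO2H/CH2Cl2 (1:4), Et3SiH (3 equiv), 0 °C; evaporate cold
Reagents that add atoms: none
Why: Acidolysis of the tert-butyl ester by alkyl–oxygen cleavage (E1-type loss of the tert-butyl cation) leaves both aryl esters and the methyl ethers intact, Et3SiH traps the cation by hydride transfer so that electron-rich ring B is not tert-butylated, and low temperature with short exposure limits decarboxylation of the β-resorcylic acid.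

**Compound list**

1 | 3,5-dimethoxybenzaldehyde | COc1cc(C=O)cc(OC)c1 | starting material
2 | 1,3-dimethoxy-5-(prop-1-en-1-yl)benzene (E/Z mixture) | CC=Cc1cc(OC)cc(OC)c1 | intermediate
3 | 1,3-dimethoxy-5-propylbenzene | CCCc1cc(OC)cc(OC)c1 | intermediate
4 | 2-bromo-1,5-dimethoxy-3-propylbenzene | CCCc1cc(OC)cc(OC)c1Br | intermediate
5 | (2,4-dimethoxy-6-propylphenyl)lithium (not isolated) | [Li]c1c(CCC)cc(OC)cc1OC | intermediate
6 | lithium 2,4-dimethoxy-6-propylbenzoate (not isolated) | [Li+].[O-]C(=O)c1c(CCC)cc(OC)cc1OC | intermediate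
7 | 2,4-dimethoxy-6-propylbenzoic acid | CCCc1cc(OC)cc(OC)c1C(=O)O | intermediate
8 | tert-butyl 4-chloro-3-oxobutanoate | CC(C)(C)OC(=O)CC(=O)CCl | starting material
9 | caesium 2,4-dimethoxy-6-propylbenzoate (not isolated) | [Cs+].[O-]C(=O)c1c(CCC)cc(OC)cc1OC | intermediate
10 | tert-butyl 4-[(2,4-dimethoxy-6-propylbenzoyl)oxy]-3-oxobutanoate | CCCc1cc(OC)cc(OC)c1C(=O)OCC(=O)CC(=O)OC(C)(C)C | intermediate
11 | ethyl 3-oxohexanoate | CCCC(=O)CC(=O)OCC | starting material
12 | ethyl 2-(2-propyl-1,3-dioxolan-2-yl)acetate | CCCC1(CC(=O)OCC)OCCO1 | intermediate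
13 | lithium 2-(2-propyl-1,3-dioxolan-2-yl)acetate (not isolated) | [Li+].CCCC1(CC(=O)[O-])OCCO1 | intermediate
14 | 2-(2-propyl-1,3-dioxolan-2-yl)acetic acid | CCCC1(CC(=O)O)OCCO1 | intermediate
15 | 1-(1H-imidazol-1-yl)-2-(2-propyl-1,3-dioxolan-2-yl)ethan-1-one (not isolated) | CCCC1(CC(=O)n2ccnc2)OCCO1 | intermediate
16 | N-methoxy-N-methyl-2-(2-propyl-1,3-dioxolan-2-yl)acetamide | CCCC1(CC(=O)N(C)OC)OCCO1 | intermediate
17 | dilithium dienediolate (dianion) of 10 (not isolated) | [Li+].[Li+].CCCc1cc(OC)cc(OC)c1C(=O)OC=C([O-])C=C([O-])OC(C)(C)C | intermediate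
18 | dilithium tetrahedral adduct of 17 with 16 (not isolated) | [Li+].[Li+].CCCC1(CC([O-])(N(C)OC)C(OC(=O)c2c(CCC)cc(OC)cc2OC)C(=O)C=C([O-])OC(C)(C)C)OCCO1 | intermediate
19 | tert-butyl 4-[(2,4-dimethoxy-6-propylbenzoyl)oxy]-3,5-dioxo-6-(2-propyl-1,3-dioxolan-2-yl)hexanoate (racemic) | CCCC1(CC(=O)C(OC(=O)c2c(CCC)cc(OC)cc2OC)C(=O)CC(=O)OC(C)(C)C)OCCO1 | intermediate
20 | tert-butyl 4-[(2,4-dimethoxy-6-propylbenzoyl)oxy]-3,5,7-trioxodecanoate (racemic, enolizable) | CCCC(=O)CC(=O)C(OC(=O)c1c(CCC)cc(OC)cc1OC)C(=O)CC(=O)OC(C)(C)C | intermediate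
21 | tert-butyl 3-[(2,4-dimethoxy-6-propylbenzoyl)oxy]-6-hydroxy-2,4-dioxo-6-propylcyclohexane-1-carboxylate (diastereomer mixture, not isolated) | CCCC1(O)CC(=O)C(OC(=O)c2c(CCC)cc(OC)cc2OC)C(=O)C1C(=O)OC(C)(C)C | intermediate
22 | tert-butyl 3-[(2,4-dimethoxy-6-propylbenzoyl)oxy]-2,4-dihydroxy-6-propylbenzoate | CCCc1cc(OC)cc(OC)c1C(=O)Oc1c(O)cc(CCC)c(C(=O)OC(C)(C)C)c1O | intermediate
23 | 3-[(2,4-dimethoxy-6-propylbenzoyl)oxy]-2,4-dihydroxy-6-propylbenzoic acid | CCCc1cc(OC)cc(OC)c1C(=O)Oc1c(O)cc(CCC)c(C(=O)O)c1O | target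

**Count**

Total steps: 12. Longest linear sequence: 9 steps (steps 1–5 and 9–12); the side branch is steps 6–8.

**Steps most likely to fail**

1. Step 11 (key step). The C2 or C6 enolate, or an enol oxygen, may attack the aroyl carbonyl on the C4 oxygen (acyl transfer, or Knoevenagel-type closure to a furanone) faster than C2 adds to the C7 ketone.
The fallback takes the acyl group out of the cyclization and forms the depside bond on the finished ring. It sets out from 8 and comes back at 22. NaH (2 equiv) and benzyl alcohol in THF would convert 8 into tert-butyl 4-(benzyloxy)-3-oxobutanoate F1. Its LiN(iPr)2 dianion would be acylated with 16 to tert-butyl 4-(benzyloxy)-3,5-dioxo-6-(2-propyl-1,3-dioxolan-2-yl)hexanoate F2. pTsOH in wet acetone would give tert-butyl 4-(benzyloxy)-3,5,7-trioxodecanoate F3. Cs2CO3 would fold this to tert-butyl 3-(benzyloxy)-2,4-dihydroxy-6-propylbenzoate F4, since an ether oxygen on C4 can neither migrate nor be attacked. MOMCl with iPr2NEt (NaH for the chelated 2-OH) would give tert-butyl 3-(benzyloxy)-2,4-bis(methoxymethoxy)-6-propylbenzoate F5. H2 over Pd/C would free tert-butyl 3-hydroxy-2,4-bis(methoxymethoxy)-6-propylbenzoate F6. Acid 7 with oxalyl chloride and catalytic DMF would give 2,4-dimethoxy-6-propylbenzoyl chloride F7. F7 would acylate the sodium phenoxide of F6 (NaH, THF) to tert-butyl 3-[(2,4-dimethoxy-6-propylbenzoyl)oxy]-2,4-bis(methoxymethoxy)-6-propylbenzoate F8. Dilute HCl in MeOH/THF would remove both MOM ethers and give 22.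

2. Step 9. The C4 carbanion of the dianion may transfer the aroyl group intramolecularly (O-to-C or O-to-O shift), or may add too slowly to the amide for steric reasons, with lateral deprotonation of the ortho propyl group competing.
The fallback uses a single vinylogous enolate with the C1–C3 unit masked as a dioxinone, so no C2 enolate is present. It sets out from 9 and comes back at 19. Caesium salt 9 would alkylate 6-(chloromethyl)-2,2-dimethyl-4H-1,3-dioxin-4-one in DMF to give (2,2-dimethyl-4-oxo-4H-1,3-dioxin-6-yl)methyl 2,4-dimethoxy-6-propylbenzoate F9. LiN(SiMe3)2 (2 equiv, THF, −78 °C) would form the dienolate, which would be acylated at the exocyclic carbon by acyl imidazole 15 (here isolated by a cold aqueous wash) to give 1-(2,2-dimethyl-4-oxo-4H-1,3-dioxin-6-yl)-2-oxo-3-(2-propyl-1,3-dioxolan-2-yl)propyl 2,4-dimethoxy-6-propylbenzoate F10. Heating F10 in toluene with tert-butanol at 110 °C would expel acetone, and trapping of the acylketene by the alcohol would give 19.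

3. Step 12. The freed β-resorcylic acid may protodecarboxylate in strong acid, ring B may be tert-butylated, or the depside acyl group may migrate.
The fallback replaces acidolysis by a neutral hydrogenolysis endgame with a benzyl ester. It sets out from 9 and comes back at 23. Salt 9 would alkylate benzyl 4-chloro-3-oxobutanoate to give benzyl 4-[(2,4-dimethoxy-6-propylbenzoyl)oxy]-3-oxobutanoate F11. Dianion acylation with 16 as in step 9 would give benzyl 4-[(2,4-dimethoxy-6-propylbenzoyl)oxy]-3,5-dioxo-6-(2-propyl-1,3-dioxolan-2-yl)hexanoate F12. Deketalization as in step 10 would give benzyl 4-[(2,4-dimethoxy-6-propylbenzoyl)oxy]-3,5,7-trioxodecanoate F13. Mild carbonate folding as in step 11 would give benzyl 3-[(2,4-dimethoxy-6-propylbenzoyl)oxy]-2,4-dihydroxy-6-propylbenzoate F14; a primary ester is more open to Claisen closure, so the mildest base would be used. H2 over Pd/C in EtOAc would then give 23.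

**Further compounds**

F1 | step 11 | tert-butyl 4-(benzyloxy)-3-oxobutanoate | CC(C)(C)OC(=O)CC(=O)COCc1ccccc1
F2 | step 11 | tert-butyl 4-(benzyloxy)-3,5-dioxo-6-(2-propyl-1,3-dioxolan-2-yl)hexanoate | CCCC1(CC(=O)C(OCc2ccccc2)C(=O)CC(=O)OC(C)(C)C)OCCO1
F3 | step 11 | tert-butyl 4-(benzyloxy)-3,5,7-trioxodecanoate | CCCC(=O)CC(=O)C(OCc1ccccc1)C(=O)CC(=O)OC(C)(C)C
F4 | step 11 | tert-butyl 3-(benzyloxy)-2,4-dihydroxy-6-propylbenzoate | CCCc1cc(O)c(OCc2ccccc2)c(O)c1C(=O)OC(C)(C)C
F5 | step 11 | tert-butyl 3-(benzyloxy)-2,4-bis(methoxymethoxy)-6-propylbenzoate | CCCc1cc(OCOC)c(OCc2ccccc2)c(OCOC)c1C(=O)OC(C)(C)C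
F6 | step 11 | tert-butyl 3-hydroxy-2,4-bis(methoxymethoxy)-6-propylbenzoate | CCCc1cc(OCOC)c(O)c(OCOC)c1C(=O)OC(C)(C)C
F7 | step 11 | 2,4-dimethoxy-6-propylbenzoyl chloride | CCCc1cc(OC)cc(OC)c1C(Cl)=O
F8 | step 11 | tert-butyl 3-[(2,4-dimethoxy-6-propylbenzoyl)oxy]-2,4-bis(methoxymethoxy)-6-propylbenzoate | CCCc1cc(OC)cc(OC)c1C(=O)Oc1c(OCOC)cc(CCC)c(C(=O)OC(C)(C)C)c1OCOC
F9 | step 9 | (2,2-dimethyl-4-oxo-4H-1,3-dioxin-6-yl)methyl 2,4-dimethoxy-6-propylbenzoate | CCCc1cc(OC)cc(OC)c1C(=O)OCC1=CC(=O)OC(C)(C)O1
F10 | step 9 | 1-(2,2-dimethyl-4-oxo-4H-1,3-dioxin-6-yl)-2-oxo-3-(2-propyl-1,3-dioxolan-2-yl)propyl 2,4-dimethoxy-6-propylbenzoate | CCCc1cc(OC)cc(OC)c1C(=O)OC(C(=O)CC1(CCC)OCCO1)C1=CC(=O)OC(C)(C)O1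
F11 | step 12 | benzyl 4-[(2,4-dimethoxy-6-propylbenzoyl)oxy]-3-oxobutanoate | CCCc1cc(OC)cc(OC)c1C(=O)OCC(=O)CC(=O)OCc1ccccc1
F12 | step 12 | benzyl 4-[(2,4-dimethoxy-6-propylbenzoyl)oxy]-3,5-dioxo-6-(2-propyl-1,3-dioxolan-2-yl)hexanoate | CCCC1(CC(=O)C(OC(=O)c2c(CCC)cc(OC)cc2OC)C(=O)CC(=O)OCc2ccccc2)OCCO1
F13 | step 12 | benzyl 4-[(2,4-dimethoxy-6-propylbenzoyl)oxy]-3,5,7-trioxodecanoate | CCCC(=O)CC(=O)C(OC(=O)c1c(CCC)cc(OC)cc1OC)C(=O)CC(=O)OCc1ccccc1
F14 | step 12 | benzyl 3-[(2,4-dimethoxy-6-propylbenzoyl)oxy]-2,4-dihydroxy-6-propylbenzoate | CCCc1cc(OC)cc(OC)c1C(=O)Oc1c(O)cc(CCC)c(C(=O)OCc2ccccc2)c1O
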